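Count the Q before anything else.

the same everywhere: G 0.11 M

| charge | Q | remark | time |
|---|---|---|---|
| beta | 0.14 M | run made earlier |  |
| alpha | 0.18 M | run made earlier |  |
| delta | 0.26 M | run made earlier |  |
| Saturday's | 0.165 M |  | 12 min |
| Wednesday's | 0.110 M |  | 12 min |
| Friday's | 0.275 M |  | 12 min |

| run | time / min | J / % | G / % |
|---|---|---|---|
| beta | 1.33 | 1 | 48 |
| beta | 2.50 | 1 | 34 |
| beta | 4.00 | 8 | 28 |
| beta | 5.00 | 8 | 27 |
| beta | 6.00 | 6 | 22 |
| alpha | 0.500 | 5 | 66 |
| alpha | 1.50 | 0 | 35 |
| alpha | 3.00 | 6 | 21 |
| alpha | 4.00 | 8 | 14 |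
| alpha | 6.00 | 15 | 15 |
| delta | 0.500 | 0 | 53 |
| delta | 1.50 | 6 | 25 |
| delta | 3.00 | 17 | 11 |
| delta | 4.00 | 24 | 6 |
| delta | 6.00 | 29 | 6 |

(each reading ± 2 percentage points)

- steps that have been proposed: G + Q -> E + X; X + Q -> E + L; L + Q <-> E + J; J + Q -> D

* which of these holds the largest part of the G at the end of Saturday's (L / J / G / X)
* which of these holds the largest part of the G at the end of Wednesday's (L / J / G / X)
* which of these holds the largest part of the G at the end of Friday's (L / J / G / X)
* J at the end of Friday's, in percent of the G charged

Which given numbers must we know well? The time can be rough: J in delta gained 5 percentage points from 4.00 min to 6.00 min. The rate of the first exchange can be rough too, since G in delta read 6 % at 4.00 min. The charges are another matter. From delta's 0.26 M to Friday's 0.275 M is a small step in Q, yet the spare Q moves from 36.4 % to 50.0 % of the G charged. By spare Q we mean the Q charged less two per G, taken per G charged.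

With q the free Q per G charged, the proposed steps give q + J + 2D − X − 2G = spare at every moment. Saturday's spare is −50.0 % and Wednesday's is −100 %. A negative spare makes Q the limiting reagent of the first two exchanges. We commit to this budget, not to a value of J.

The forecast names L for Saturday's, X for Wednesday's and L for Friday's, with J at 38 % (29 % to 46 %). It adds: “Reversal and J → D are poorly known, so J could be somewhat lower.”

The flasks give X for Saturday's (42.1 %, L 34.0 %), X for Wednesday's and L for Friday's. Friday's J is 28.8 %, which is 9.2 points under the forecast.

    G + Q → E + X (k = 5.30 /M/min)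
    X + Q → E + L (k = 3.00 /M/min)
    L + Q ⇌ E + J (K = 6.70, k = 3.20 /M/min)
    J + Q → D (k = 0.720 /M/min)

Friday's is not at rest at 12 min: its slowest mode has a half-life of 27.9 min, longer than the time. Its balance then reads 50.0 %, the spare. Saturday's at 120 min reads −50.0 %, with X at 37.0 % and G at 8.20 % still standing. Friday's at 120 min reads 50.0 %, but the content has moved: D has risen to 19.7 %, L to 70.6 %, and J has fallen to 8.21 %.

Readings and results are calculated with constants of no real substance; the scatter is artificial.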